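Equal amounts went in: 0.050 M of solid Q and 0.0500 M of G. Q dissolves as J, J takes up G to give J.G, and G also pairs with itself to G2.

Q 0.050 M; G 0.0500 M; time 5.0 min

- J.G and G.J.G together at 5.0 min, in percent of the Q charged
- the change that raises the amount of J.G and G.J.G together at 5.0 min, in percent of the Q charged most ("none" if none brings more than 2 percentage points) (alder / oak / cedar / none)
- amount of J.G and G.J.G together at 5.0 min, in percent of the Q charged, after cedar

- alder: doubling the solubility in step 4, all else as stated
- oak: doubling the amount of G, all else as stated
- cedar: doubling the dissolution coefficient of step 4, all else as stated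

    2 G → G2 (k1 = 0.098 L mol⁻¹ s⁻¹)
    J + G → J.G (k2 = 0.23 L mol⁻¹ s⁻¹)
    G + J.G ⇌ G.J.G, settled at all times (K3 = 57 L mol⁻¹)
    Q ⇌ J, rate k4*(cs4 - [J]) while solid is left; crystals form when [J] > cs4 (cs4 = 32 mM, k4 = 0.020 s⁻¹)

1. On the fastest rung, G and J.G stood at balance with G.J.G at every moment. The answer counts both forms, but each G.J.G holds a second G, and at the starting [G] the balance stood at 2.9 G.J.G to each J.G. I left that bound G out of the reckoning below, as a simplification.

2. Next came dissolution, on a time scale of 0.833 min, with [J] climbing toward its solubility of 32 mM.

3. G pairing with itself came after that, with a first half-life of 1.70 min, longer than the dissolution time.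

4. Capture of G by J at full solubility was slower, at 2.26 min, yet still shorter than the 5.0 min run.

5. I replaced the rising curve of [J] by its mean over the run, 26.7 mM. Capture then became pseudo-first-order in G, and the sharing of G could be solved by hand. This gave 26.7 mM, which I called the catch: the J.G formed by the end of the run when G is shared between self-pairing and capture at mean [J]. In the flask that was 53.4% of the Q charged. The Q charge does not enter it.

6. Oak raised my catch to 81.7%. For alder the doubled solubility, 64.0 mM, exceeded the 50 mM of Q, so I used the Q charge as the ceiling and got 66.1%. I chose oak.

7. The forecast differed: 39% (35% to 43%), best change alder, 44% after cedar (39% to 49%). Of alder, the doubled solubility, it said that it “should beat doubling G, much of which dimerises”.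

8. The simulation gave 39.2%, best change oak with 13 percentage points against 8.9 points for alder, and 44.5% after cedar.

9. My catch stood 14 points above the result. The rates show the sharing of G shifting along the run: at 1.03 min capture used G at 0.91 times the rate of self-pairing, and at 5.00 min at 8.7 times, with free G then at 8.11% of its charge.

10. With 0.12 M of Q in the neighbouring flask, the same catch gives 22.3% of that charge. The computed result there is 16.3%, with 58.6% of the Q still solid.

Its constants were chosen freely; no experiment stands behind them.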